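**Retrosynthetic overview**
- The target is cut at the bond between the bridging CH2 and the quaternary ring carbon of ring A. That bond is made last, by anodic oxidation of the ring methyl of the ring B aminodienone to a protonated aza-quinone methide that is captured by the enol of the ring A acyloxy dienone.
- Both rings come from one cyclohexadienone diol. O-acylation of its tertiary OH gives the ring A piece; C-acylation and then amination give the ring B piece. Both acyl groups come from (R)-2-methylbutanoic acid.
- The carbocycle is closed by Dieckmann-type attack of a methoxy dienolate on the lactone carbonyl of a C-acylated L-lactic acid dioxolanone; this expels pivaldehyde and frees the tertiary alcohol.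
- Ring order: temporary dioxolanone, then the six-membered carbocycle (used twice, as ring A and ring B), then union of the two rings.

Assumption: (R)-2-methylbutanoic acid and L-lactic acid are bought as single enantiomers; enolisable dienones are drawn as one tautomer, so the CIP letter at the carbinol carbon changes with the tautomer (S in 9 and 13, R in 15, 16 and 18) without any change in geometry.

**Step 1**
Reactants: 1 (2S)-2-hydroxypropanoic acid (L-lactic acid); 2 2,2-dimethylpropanal (pivaldehyde)
Product: 3 (2S,5S)-2-tert-butyl-5-methyl-1,3-dioxolan-4-one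
Conditions: 2 (1.5 equiv), TsOH·H2O (cat.), H2SO4 (cat.), pentane, reflux, Dean–Stark; recrystallise from pentane at −78 °C
Reagents that add atoms: none
Why: Acid-catalysed acetalisation in which the lactate centre favours the cis acetal (about 4:1, pure after cold crystallisation), so the new acetal carbon is set by the purchased stereocentre.

**Step 2**
Reactants: 3 (2S,5S)-2-tert-butyl-5-methyl-1,3-dioxolan-4-one; 4 pent-2-ynoic acid
Product: 7 (2S,5R)-2-tert-butyl-5-methyl-5-(pent-2-ynoyl)-1,3-dioxolan-4-one, via pent-2-ynoyl chloride 5 (not isolated), via lithium enolate 6 (not isolated)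
Conditions: 4, (COCl)2, CH2Cl2, rt, evaporate; 3, LiN(SiMe3)2 (1.05 equiv), THF, −78 °C; enolate cannulated into 5 (1.3 equiv), THF, −78 °C
Reagents that add atoms: none
Why: C-acylation of an ester enolate by an acid chloride under self-regeneration of stereocentres: the electrophile enters anti to the tert-butyl group and takes the place of the former H, so the quaternary carbinol carbon is set by the acetal centre.

**Step 3**
Reactants: 7 (2S,5R)-2-tert-butyl-5-methyl-5-(pent-2-ynoyl)-1,3-dioxolan-4-one
Product: 9 (6S)-5,6-dihydroxy-3-methoxy-4,6-dimethylcyclohexa-2,4-dien-1-one, via methoxy enone 8 (not isolated)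
Conditions: MeOH (1.5 equiv), PMe3 (10 mol %), CH2Cl2, 0 °C; evaporate; LiN(iPr)2 (2.5 equiv), THF, −78 → −20 °C; 1 M HCl
Reagents that add atoms: methanol CO
Why: Phosphine-catalysed oxa-Michael addition of MeOH to the ynone, then γ-deprotonation of the β-methoxy enone (its α′ carbon is quaternary) and 6-(enolendo)-exo-trig Claisen (Dieckmann-type) attack on the lactone carbonyl, which expels pivaldehyde and frees the tertiary alcohol without touching the carbinol stereocentre.

**Step 4**
Reactants: 9 (6S)-5,6-dihydroxy-3-methoxy-4,6-dimethylcyclohexa-2,4-dien-1-one; 10 (2R)-2-methylbutanoic acid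
Product: 13 (1S)-2-hydroxy-4-methoxy-1,3-dimethyl-6-oxocyclohexa-2,4-dien-1-yl (2R)-2-methylbutanoate, via acid chloride 11 (not isolated), via dilithium salt 12 (not isolated)
Conditions: 10, (COCl)2, DMF (cat.), CH2Cl2, 0 °C → rt, evaporate; 9, LiN(SiMe3)2 (2.2 equiv), THF, −78 °C; add 11 (1.05 equiv), −78 → −20 °C; 1 M HCl
Reagents that add atoms: none
Why: O-acylation of an alkoxide: in the dianion the localised tertiary alkoxide is far more basic and nucleophilic than the delocalised vinylogous carboxylate (and any enol ester formed passes its acyl group on to the alkoxide), so one equivalent of acid chloride gives the tertiary ester with both stereocentres untouched.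

**Step 5**
Reactants: 9 (6S)-5,6-dihydroxy-3-methoxy-4,6-dimethylcyclohexa-2,4-dien-1-one; 10 (2R)-2-methylbutanoic acid
Product: 15 (6R)-5,6-dihydroxy-3-methoxy-2,6-dimethyl-4-[(2R)-2-methylbutanoyl]cyclohexa-2,4-dien-1-one, via enol ester 14 (not isolated)
Conditions: 10 (1.1 equiv), DCC (1.2 equiv), DMAP (1.2 equiv), CH2Cl2, 0 °C → rt
Reagents that add atoms: none
Why: Steglich esterification of the vinylogous acid followed by DMAP-mediated O-to-C acyl migration (the standard entry to 2-acyl-1,3-diones), which ends at the unsubstituted ring carbon because only that triketone can enolise; no stereocentre is touched.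

**Step 6**
Reactants: 15 (6R)-5,6-dihydroxy-3-methoxy-2,6-dimethyl-4-[(2R)-2-methylbutanoyl]cyclohexa-2,4-dien-1-one
Product: 16 (6R)-5-amino-6-hydroxy-3-methoxy-2,6-dimethyl-4-[(2R)-2-methylbutanoyl]cyclohexa-2,4-dien-1-one
Conditions: NH4OAc (10 equiv), EtOH, 4 Å molecular sieves, 50 °C
Reagents that add atoms: ammonium acetate CC(=O)[O-].[NH4+]
Why: Enaminone formation (vinylogous acid to vinylogous amide) by addition–elimination of NH3 at the ring carbon of the endocyclic enol, the α-branched exocyclic carbonyl being the slower site; the mild temperature avoids α-ketol rearrangement, so the configuration is kept.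

**Step 7**
Reactants: 16 (6R)-5-amino-6-hydroxy-3-methoxy-2,6-dimethyl-4-[(2R)-2-methylbutanoyl]cyclohexa-2,4-dien-1-one; 13 (1S)-2-hydroxy-4-methoxy-1,3-dimethyl-6-oxocyclohexa-2,4-dien-1-yl (2R)-2-methylbutanoate
Product: 18 Gilluone B, via iminium tetrafluoroborate 17 (not isolated)
Conditions: divided cell (glass frit), carbon felt anode, Pt cathode; anolyte 16, Bu4NBF4 (0.3 M), CH2Cl2, −78 °C, constant current, 2.2 F/mol; catholyte CF3SO3H, Bu4NBF4, CH2Cl2; then 13 (1.2 equiv), 2,6-di-tert-butyl-4-methylpyridine (2.5 equiv) added to the anolyte, −78 → −30 °C; cold NaHCO3 quench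
Reagents that add atoms: none
Why: Proposed new method: low-temperature anodic two-electron oxidation of the ring methyl of 16 (radical cation, proton loss, second electron transfer) should give the N-protonated aza-quinone methide 17 as a cation pool, protected from over-oxidation by its charge and from competing oxidation of 13 because 13 is added only after the current is off; the methyl-bearing enol carbon C-5 of 13 then adds to the exocyclic CH2 anti to the bulky acyloxy group on C-1, forming the inter-ring C–C bond and the (R)-quaternary centre under control of the lactate-derived carbinol centre; the closest known reaction types are cation-pool generation of N-acyliminium and diarylcarbenium ions by anodic C–H oxidation, anodic benzylic oxidation of p-cresol-type compounds to quinone methides, and Michael additions of cyclic 1,3-diones to quinone methides.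

**Compound list**
1 | (2S)-2-hydroxypropanoic acid (L-lactic acid) | C[C@H](O)C(=O)O | starting material
2 | 2,2-dimethylpropanal (pivaldehyde) | CC(C)(C)C=O | starting material
3 | (2S,5S)-2-tert-butyl-5-methyl-1,3-dioxolan-4-one | C[C@@H]1O[C@H](C(C)(C)C)OC1=O | intermediate
4 | pent-2-ynoic acid | CCC#CC(=O)O | starting material
5 | pent-2-ynoyl chloride | CCC#CC(=O)Cl | intermediate
6 | lithium (2S)-2-tert-butyl-5-methyl-1,3-dioxol-4-olate (lithium enolate of 3) | [Li+].CC1=C([O-])O[C@@H](C(C)(C)C)O1 | intermediate
7 | (2S,5R)-2-tert-butyl-5-methyl-5-(pent-2-ynoyl)-1,3-dioxolan-4-one | C[C@]1(C(=O)C#CCC)O[C@H](C(C)(C)C)OC1=O | intermediate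
8 | (2S,5R)-2-tert-butyl-5-[(2E)-3-methoxypent-2-enoyl]-5-methyl-1,3-dioxolan-4-one | C[C@]1(C(=O)/C=C(/OC)CC)O[C@H](C(C)(C)C)OC1=O | intermediate
9 | (6S)-5,6-dihydroxy-3-methoxy-4,6-dimethylcyclohexa-2,4-dien-1-one | O[C@]1(C)C(=O)C=C(OC)C(C)=C1O | intermediate
10 | (2R)-2-methylbutanoic acid | CC[C@@H](C)C(=O)O | starting material
11 | (2R)-2-methylbutanoyl chloride | CC[C@@H](C)C(=O)Cl | intermediate
12 | dilithium salt of 9 (tertiary alkoxide and enolate) | [Li+].[Li+].[O-][C@]1(C)C(=O)C=C(OC)C(C)=C1[O-] | intermediate
13 | (1S)-2-hydroxy-4-methoxy-1,3-dimethyl-6-oxocyclohexa-2,4-dien-1-yl (2R)-2-methylbutanoate | CC[C@@H](C)C(=O)O[C@]1(C)C(=O)C=C(OC)C(C)=C1O | intermediate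
14 | (6R)-6-hydroxy-3-methoxy-4,6-dimethyl-5-oxocyclohexa-1,3-dien-1-yl (2R)-2-methylbutanoate | CC1=C(OC)C=C(OC(=O)[C@H](C)CC)[C@@](C)(O)C1=O | intermediate
15 | (6R)-5,6-dihydroxy-3-methoxy-2,6-dimethyl-4-[(2R)-2-methylbutanoyl]cyclohexa-2,4-dien-1-one | CC1=C(OC)C(C(=O)[C@H](C)CC)=C(O)[C@@](C)(O)C1=O | intermediate
16 | (6R)-5-amino-6-hydroxy-3-methoxy-2,6-dimethyl-4-[(2R)-2-methylbutanoyl]cyclohexa-2,4-dien-1-one | CC1=C(OC)C(C(=O)[C@H](C)CC)=C(N)[C@@](C)(O)C1=O | intermediate
17 | (6R)-6-hydroxy-3-methoxy-6-methyl-4-methylidene-2-[(2R)-2-methylbutanoyl]-5-oxocyclohex-2-en-1-iminium tetrafluoroborate | C=C1C(OC)=C(C(=O)[C@H](C)CC)C(=[NH2+])[C@@](C)(O)C1=O.F[B-](F)(F)F | intermediate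
18 | Gilluone B, (1R,5R)-5-{[(5R)-4-amino-5-hydroxy-2-methoxy-5-methyl-3-[(2R)-2-methylbutanoyl]-6-oxocyclohexa-1,3-dien-1-yl]methyl}-4-methoxy-1,5-dimethyl-2,6-dioxocyclohex-3-en-1-yl (2R)-2-methylbutanoate | CC[C@@H](C)C(=O)O[C@]1(C)C(=O)C=C(OC)[C@@](C)(CC2=C(OC)C(C(=O)[C@H](C)CC)=C(N)[C@@](C)(O)C2=O)C1=O | target

**Step count and risks**
Total steps: 7. Longest linear sequence: 6 (steps 1, 2, 3, 5, 6, 7); step 4 is the one-step branch from 9.

Most likely to fail, first: step 7 (the proposed new anodic coupling). The cation pool may not form cleanly or may be captured by a second molecule of 16. The enol of 13 may react at C-3 instead of C-5, or on the face syn to the acyloxy group. The C-5 adduct may also revert on warming, since the C-3 isomer keeps the vinylogous acid and is probably the more stable one. The fallback uses known chemistry and sets out from 16: Wohl–Ziegler bromination of the activated ring methyl (N-bromosuccinimide, azobisisobutyronitrile cat., PhCF3, 75 °C) gives (6R)-5-amino-2-(bromomethyl)-6-hydroxy-3-methoxy-6-methyl-4-[(2R)-2-methylbutanoyl]cyclohexa-2,4-dien-1-one F1, which is used crude to C-alkylate the cesium enolate of 13 (Cs2CO3, MeCN, −20 °C) and comes back to the route at 18.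

Second: step 3. The γ-deprotonation and ring closure onto the dioxolanone may lose out to retro-Claisen cleavage of the non-enolisable keto lactone or to a dienolate geometry that cannot cyclise. The fallback sets out from 3 and installs the methoxy group last. The enolate of 3 is C-acetylated with acetyl chloride to (2S,5R)-5-acetyl-2-tert-butyl-5-methyl-1,3-dioxolan-4-one F2. Its lithium enolate (LiN(iPr)2, 2 equiv) is acylated with N-propanoylimidazole to (2S,5R)-2-tert-butyl-5-methyl-5-(3-oxopentanoyl)-1,3-dioxolan-4-one F3. The β-diketone dianion of F3 (LiN(iPr)2, 2.2 equiv) closes the ring through its terminal carbanion onto the lactone carbonyl, with loss of pivaldehyde, to the triketone drawn as its enol (6S)-3,5,6-trihydroxy-4,6-dimethylcyclohexa-2,4-dien-1-one F4. HC(OMe)3, MeOH and TsOH then etherify the least hindered carbonyl, and the sequence comes back to the route at 9.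

Third: step 6. Ammonia may condense at the exocyclic acyl carbon instead of the ring carbon, or merely form the ammonium salt of the acidic triketone. The fallback sets out from 15: O-methylation of the ring enol with Me3SiCHN2 (MeOH/toluene, 0 °C) gives (6R)-6-hydroxy-3,5-dimethoxy-2,6-dimethyl-4-[(2R)-2-methylbutanoyl]cyclohexa-2,4-dien-1-one F5, whose 5-methoxy group is displaced by NH3 in MeOH at rt by addition–elimination, coming back to the route at 16.

**Further compounds**
F1 | step 7 | (6R)-5-amino-2-(bromomethyl)-6-hydroxy-3-methoxy-6-methyl-4-[(2R)-2-methylbutanoyl]cyclohexa-2,4-dien-1-one | BrCC1=C(OC)C(C(=O)[C@H](C)CC)=C(N)[C@@](C)(O)C1=O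
F2 | step 3 | (2S,5R)-5-acetyl-2-tert-butyl-5-methyl-1,3-dioxolan-4-one | C[C@]1(C(C)=O)O[C@H](C(C)(C)C)OC1=O
F3 | step 3 | (2S,5R)-2-tert-butyl-5-methyl-5-(3-oxopentanoyl)-1,3-dioxolan-4-one | C[C@]1(C(=O)CC(=O)CC)O[C@H](C(C)(C)C)OC1=O
F4 | step 3 | (6S)-3,5,6-trihydroxy-4,6-dimethylcyclohexa-2,4-dien-1-one | O[C@]1(C)C(=O)C=C(O)C(C)=C1O
F5 | step 6 | (6R)-6-hydroxy-3,5-dimethoxy-2,6-dimethyl-4-[(2R)-2-methylbutanoyl]cyclohexa-2,4-dien-1-one | CC1=C(OC)C(C(=O)[C@H](C)CC)=C(OC)[C@@](C)(O)C1=O
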